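**Target:** (1S,2R,3R)-1-(4-hydroxy-3,5-dimethoxyphenyl)-2,3-bis(hydroxymethyl)-6,8-dimethoxy-1,2,3,4-tetrahydronaphthalen-7-ol (CNP0153696.1), the all-trans aryltetralin.

## Retrosynthetic overview

1. Tetralin numbering is used throughout: C1 bears pendant ring C, C2 and C3 bear the CH2OH carbons C9 and C10, C4 is CH2, and ring A is C4a–C8a with OMe on C6 and C8 and OH on C7.
2. The strategy rests on two features: ring A carries three contiguous oxygens (C6, C7, C8) directly beside the C8a ring fusion, and ring B with its trans C2/C3 arms is a reduced C2-symmetric trans-cyclohex-4-ene-1,2-dicarboxylic acid. Ring A is therefore cut at C5–C4a and C8–C8a into a 2-benzyloxy-1,3-dimethoxy-1-silyloxybutadiene and the 2-bromo enone of ring B ((4+2) addition, then loss of MeOH and HBr).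
3. The ring B enone comes from the (1R,2R)-diacid by reduction, benzylation, SeO2 allylic hydroxylation, oxidation and α-bromination. SeO2 is chosen because its ene/[2,3] sequence returns the C=C to its place and puts the carbonyl next to a ring stereocentre; radical allylic oxidants would oxygenate mainly the far, less hindered allyl terminus and give the 4,5-disubstituted enone.
4. The endgame is O-methylation at C8, aryl-cerium addition to the C1 ketone, ionic hydrogenation to set C1, and global hydrogenolysis.
5. Ring order: ring B (chiral pool), then ring A (cycloaddition–aromatisation), then pendant ring C attached last.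

Key step: step 10

Remark: the carbinol centres of the allylic alcohol and of the C1 diarylcarbinol, the enol-ether geometry of the β-methoxy enoate and the ketene-acetal geometry of the diene are inconsequential, because each is planarised or lost in a later step; their SMILES leave these elements open (the diene is drawn as the chelation-controlled isomer).

## Route

Step 1
Reactants: 1 (1R,2R)-cyclohex-4-ene-1,2-dicarboxylic acid
Product: 2 (1R,2R)-cyclohex-4-ene-1,2-diyldimethanol
Conditions: LiAlH4, THF, 0 °C → reflux; Fieser work-up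
Reagents that add atoms: none
Why: LiAlH4 hydride reduction of both carboxylic acids to primary alcohols proceeds through carboxylate salts that do not enolise, so the trans (1R,2R) centres are carried through unchanged.

Step 2
Reactants: 2 (1R,2R)-cyclohex-4-ene-1,2-diyldimethanol
Product: 3 (4R,5R)-4,5-bis[(benzyloxy)methyl]cyclohex-1-ene
Conditions: NaH, BnBr, n-Bu4NI (cat.), THF/DMF, 0 °C → rt
Reagents that add atoms: benzyl bromide, BrCc1ccccc1
Why: Williamson etherification of the two primary hydroxyls gives robust benzyl ethers that are removed together with the aryl benzyl ethers in the last step.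

Step 3
Reactants: 3 (4R,5R)-4,5-bis[(benzyloxy)methyl]cyclohex-1-ene
Product: 4 (5R,6R)-5,6-bis[(benzyloxy)methyl]cyclohex-2-en-1-ol (both C1 epimers)
Conditions: SeO2 (0.5 equiv), t-BuOOH (3 equiv, anhydrous), CH2Cl2, rt
Reagents that add atoms: selenium dioxide, O=[Se]=O; tert-butyl hydroperoxide, CC(C)(C)OO
Why: SeO2 allylic hydroxylation (ene reaction then [2,3]-sigmatropic shift) oxygenates an allylic CH2 and returns the C=C to its original position, so the carbinol carbon lies next to a ring stereocentre; the two allylic CH2 groups are exchanged by the C2 axis and give one constitution, and the new carbinol centre is left unassigned because step 4 oxidises it.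

Step 4
Reactants: 4 (5R,6R)-5,6-bis[(benzyloxy)methyl]cyclohex-2-en-1-ol
Product: 5 (5R,6R)-5,6-bis[(benzyloxy)methyl]cyclohex-2-en-1-one
Conditions: Dess–Martin periodinane, CH2Cl2, 0 °C → rt
Reagents that add atoms: none
Why: Dess–Martin oxidation of the secondary allylic alcohol gives the enone under non-basic conditions, and the only enolisable stereocentre (C6) already has the more stable trans arrangement to C5.

Step 5
Reactants: 5 (5R,6R)-5,6-bis[(benzyloxy)methyl]cyclohex-2-en-1-one
Product: 7 (5R,6R)-5,6-bis[(benzyloxy)methyl]-2-bromocyclohex-2-en-1-one, via dibromo ketone 6 (not isolated)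
Conditions: Br2, CH2Cl2, 0 °C; then Et3N, 0 °C → rt
Reagents that add atoms: bromine, BrBr
Why: Bromination–dehydrobromination, in which bromine adds to the enone C=C and Et3N removes the acidic C2–H with loss of the C3 bromide (E1cB), is the standard route to 2-bromocyclohex-2-enones and leaves the benzyl ethers and the trans C5/C6 centres untouched.

Step 6
Reactants: 8 methyl acetoacetate
Product: 9 methyl 2-diazo-3-oxobutanoate
Conditions: p-ABSA, Et3N, MeCN, 0 °C → rt
Reagents that add atoms: 4-acetamidobenzenesulfonyl azide (p-ABSA), CC(=O)Nc1ccc(cc1)S(=O)(=O)N=[N+]=[N-]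
Why: Regitz diazo transfer to the active methylene of a β-keto ester is general and high-yielding.

Step 7
Reactants: 9 methyl 2-diazo-3-oxobutanoate; 10 benzyl alcohol
Product: 11 methyl 2-(benzyloxy)-3-oxobutanoate (racemic)
Conditions: Rh2(OAc)4 (1 mol %), CH2Cl2, reflux, slow addition of 9
Reagents that add atoms: none
Why: Rhodium-carbenoid O–H insertion of a 2-diazo-1,3-dicarbonyl compound into a primary alcohol installs the C7 oxygen already differentiated as its benzyl ether.

Step 8
Reactants: 11 methyl 2-(benzyloxy)-3-oxobutanoate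
Product: 13 methyl 2-(benzyloxy)-3-methoxybut-2-enoate (E/Z mixture), via dimethyl ketal 12 (not isolated)
Conditions: HC(OMe)3, H2SO4 (cat.), rt; then heat with distillation of MeOH
Reagents that add atoms: trimethyl orthoformate, COC(OC)OC
Why: Acid-catalysed ketalisation with the orthoformate followed by loss of methanol gives the conjugated β-methoxy enoate (enol-ether formation, as for methyl 3-methoxycrotonate), whose geometry is lost in step 9.

Step 9
Reactants: 13 methyl 2-(benzyloxy)-3-methoxybut-2-enoate
Product: 15 2-(benzyloxy)-1,3-dimethoxy-1-(trimethylsilyloxy)buta-1,3-diene, via lithium dienolate 14 (not isolated)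
Conditions: LiN(i-Pr)2 (LDA), THF, −78 °C; then TMSCl, −78 °C → rt; non-aqueous work-up, used crude
Reagents that add atoms: chlorotrimethylsilane, C[Si](C)(C)Cl
Why: γ-Deprotonation of the β-methoxy enoate (no α-hydrogen is present) gives the cross-conjugated dienolate, and O-silylation gives the silyl ketene acetal diene exactly as in the preparation of the parent 1,3-dimethoxy-1-silyloxybutadiene.

Step 10
Reactants: 7 (5R,6R)-5,6-bis[(benzyloxy)methyl]-2-bromocyclohex-2-en-1-one; 15 2-(benzyloxy)-1,3-dimethoxy-1-(trimethylsilyloxy)buta-1,3-diene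
Product: 18 (2R,3R)-7-(benzyloxy)-2,3-bis[(benzyloxy)methyl]-8-hydroxy-6-methoxy-3,4-dihydronaphthalen-1(2H)-one, via bromo ketal cycloadduct 16 (not isolated), via aryl silyl ether 17 (not isolated)
Conditions: 15 (2.5 equiv), toluene, rt → 80 °C; then DBU, rt; then 1 M HCl, THF, rt
Reagents that add atoms: none
Why: The electron-rich diene 15 and the α-bromo enone 7 should combine in a normal-electron-demand Diels–Alder reaction (concerted but asynchronous, at the limit a vinylogous Mukaiyama–Michael addition followed by ring closure), the nucleophilic CH2 terminus bonding to the enone β-carbon (C5–C4a) and the ketene-acetal carbon to the bromine-bearing α-carbon (C8–C8a) to give adduct 16. Ring A is closed by this intermolecular (4+2) cycloaddition, four carbons coming from the diene and C4a/C8a from the enone, not by a tethered ring closure. DBU and the acid work-up then remove methanol (C8–OMe with a C5–H, giving a cyclohexadiene) and HBr (C8a–Br with C4a–H, driven by aromatisation), and the aryl silyl ether 17 is hydrolysed to the C8 phenol, so ring A reaches the aromatic level without an oxidant. The closest known reaction type is the cycloaddition–aromatisation of 1,3-dialkoxy-1-silyloxybutadienes with α-halo enones and haloquinones. No stereocentre is created in the product, since the sp3 centres of 16 at C4a, C8 and C8a are erased on aromatisation, while C3 is untouched and C2 (α to the ketone) already holds its more stable trans arrangement. The selectivity needed is regiochemical, and it is secured by the match between the diene polarisation (largest HOMO coefficient on CH2) and the enone (electrophilic β-carbon C4a, brominated α-carbon C8a), which places OMe on C6, OBn on C7 and OH on C8.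

Step 11
Reactants: 18 (2R,3R)-7-(benzyloxy)-2,3-bis[(benzyloxy)methyl]-8-hydroxy-6-methoxy-3,4-dihydronaphthalen-1(2H)-one
Product: 19 (2R,3R)-7-(benzyloxy)-2,3-bis[(benzyloxy)methyl]-6,8-dimethoxy-3,4-dihydronaphthalen-1(2H)-one
Conditions: MeI, K2CO3, DMF, 40–50 °C
Reagents that add atoms: iodomethane, CI
Why: Williamson O-methylation of the chelated peri phenol with a carbonate base is mild enough to leave the ketone α-centre C2 in its stable trans arrangement.

Step 12
Reactants: 20 4-bromo-2,6-dimethoxyphenol
Product: 21 2-(benzyloxy)-5-bromo-1,3-dimethoxybenzene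
Conditions: BnBr, K2CO3, DMF, 60 °C
Reagents that add atoms: benzyl bromide, BrCc1ccccc1
Why: Williamson benzylation masks the phenol so that the bromide can be converted into an organometallic reagent.

Step 13
Reactants: 19 (2R,3R)-7-(benzyloxy)-2,3-bis[(benzyloxy)methyl]-6,8-dimethoxy-3,4-dihydronaphthalen-1(2H)-one; 21 2-(benzyloxy)-5-bromo-1,3-dimethoxybenzene
Product: 24 (2R,3R)-1-[4-(benzyloxy)-3,5-dimethoxyphenyl]-7-(benzyloxy)-2,3-bis[(benzyloxy)methyl]-6,8-dimethoxy-1,2,3,4-tetrahydronaphthalen-1-ol (C1 epimers), via aryllithium 22 (not isolated), via aryldichlorocerium 23 (not isolated)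
Conditions: 21, n-BuLi, THF, −78 °C; anhydrous CeCl3, −78 °C; then 19, −78 → −40 °C; aq NH4Cl
Reagents that add atoms: none
Why: Bromine–lithium exchange and transmetalation to the weakly basic organocerium reagent allow 1,2-addition to the hindered, enolisable C1 ketone without deprotonation at C2 (organocerium addition), and the carbinol configuration does not matter because C1 is planarised in step 14.

Step 14
Reactants: 24 (2R,3R)-1-[4-(benzyloxy)-3,5-dimethoxyphenyl]-7-(benzyloxy)-2,3-bis[(benzyloxy)methyl]-6,8-dimethoxy-1,2,3,4-tetrahydronaphthalen-1-ol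
Product: 26 (1S,2R,3R)-7-(benzyloxy)-1-[4-(benzyloxy)-3,5-dimethoxyphenyl]-2,3-bis[(benzyloxy)methyl]-6,8-dimethoxy-1,2,3,4-tetrahydronaphthalene, via diarylmethyl cation 25 (not isolated)
Conditions: Et3SiH (5 equiv), CF3CO2H, CH2Cl2, −40 → 0 °C
Reagents that add atoms: none
Why: Ionic hydrogenation, in which CF3CO2H ionises the tertiary diaryl carbinol to cation 25 (stabilised by ring A through its C6 and C8 methoxy groups) and Et3SiH delivers hydride along the axis of the benzylic p orbital on the half-chair that keeps both CH2OBn arms pseudo-equatorial, anti to the pseudo-axial C2–H, so that the new C1–H is cis and the aryl group trans to the C2 arm (1S); the other half-chair is disfavoured because its axial C3 arm would be 1,3-diaxial to the incoming silane, and any benzyl ether lost to the acid is of no consequence before step 15.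

Step 15
Reactants: 26 (1S,2R,3R)-7-(benzyloxy)-1-[4-(benzyloxy)-3,5-dimethoxyphenyl]-2,3-bis[(benzyloxy)methyl]-6,8-dimethoxy-1,2,3,4-tetrahydronaphthalene
Product: 27 (1S,2R,3R)-1-(4-hydroxy-3,5-dimethoxyphenyl)-2,3-bis(hydroxymethyl)-6,8-dimethoxy-1,2,3,4-tetrahydronaphthalen-7-ol (target)
Conditions: H2 (1 atm), 10 % Pd/C, EtOAc/MeOH, rt
Reagents that add atoms: none
Why: Catalytic hydrogenolysis cleaves the two alkyl and the two aryl benzyl ethers in one operation and touches neither the methyl ethers nor the three stereocentres.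

## Compound list

1 | (1R,2R)-cyclohex-4-ene-1,2-dicarboxylic acid | C1C=CC[C@@H](C(=O)O)[C@@H]1C(=O)O | starting material
2 | (1R,2R)-cyclohex-4-ene-1,2-diyldimethanol | C1C=CC[C@@H](CO)[C@@H]1CO | intermediate
3 | (4R,5R)-4,5-bis[(benzyloxy)methyl]cyclohex-1-ene | C1C=CC[C@@H](COCc2ccccc2)[C@@H]1COCc1ccccc1 | intermediate
4 | (5R,6R)-5,6-bis[(benzyloxy)methyl]cyclohex-2-en-1-ol (C1 epimers) | OC1C=CC[C@@H](COCc2ccccc2)[C@@H]1COCc1ccccc1 | intermediate
5 | (5R,6R)-5,6-bis[(benzyloxy)methyl]cyclohex-2-en-1-one | O=C1C=CC[C@@H](COCc2ccccc2)[C@@H]1COCc1ccccc1 | intermediate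
6 | (5R,6R)-5,6-bis[(benzyloxy)methyl]-2,3-dibromocyclohexan-1-one (C2/C3 mixture) | O=C1C(Br)C(Br)C[C@@H](COCc2ccccc2)[C@@H]1COCc1ccccc1 | intermediate
7 | (5R,6R)-5,6-bis[(benzyloxy)methyl]-2-bromocyclohex-2-en-1-one | O=C1C(Br)=CC[C@@H](COCc2ccccc2)[C@@H]1COCc1ccccc1 | intermediate
8 | methyl acetoacetate | CC(=O)CC(=O)OC | starting material
9 | methyl 2-diazo-3-oxobutanoate | CC(=O)C(=[N+]=[N-])C(=O)OC | intermediate
10 | benzyl alcohol | OCc1ccccc1 | starting material
11 | methyl 2-(benzyloxy)-3-oxobutanoate (racemic) | CC(=O)C(OCc1ccccc1)C(=O)OC | intermediate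
12 | methyl 2-(benzyloxy)-3,3-dimethoxybutanoate (racemic) | COC(C)(OC)C(OCc1ccccc1)C(=O)OC | intermediate
13 | methyl 2-(benzyloxy)-3-methoxybut-2-enoate (E/Z mixture) | COC(C)=C(OCc1ccccc1)C(=O)OC | intermediate
14 | lithium dienolate of 13 (lithium 2-(benzyloxy)-1,3-dimethoxybuta-1,3-dien-1-olate) | [Li]OC(OC)=C(OCc1ccccc1)C(OC)=C | intermediate
15 | 2-(benzyloxy)-1,3-dimethoxy-1-(trimethylsilyloxy)buta-1,3-diene | C=C(OC)/C(OCc1ccccc1)=C(\OC)O[Si](C)(C)C | intermediate
16 | (2R,3R)-7-(benzyloxy)-2,3-bis[(benzyloxy)methyl]-8a-bromo-6,8-dimethoxy-8-(trimethylsilyloxy)-3,4,4a,5,8,8a-hexahydronaphthalen-1(2H)-one (mixture at C4a, C8, C8a) | O=C1C2(Br)C(OC)(O[Si](C)(C)C)C(OCc3ccccc3)=C(OC)CC2C[C@@H](COCc2ccccc2)[C@@H]1COCc1ccccc1 | intermediate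
17 | (2R,3R)-7-(benzyloxy)-2,3-bis[(benzyloxy)methyl]-6-methoxy-8-(trimethylsilyloxy)-3,4-dihydronaphthalen-1(2H)-one | O=C1c2c(O[Si](C)(C)C)c(OCc3ccccc3)c(OC)cc2C[C@@H](COCc2ccccc2)[C@@H]1COCc1ccccc1 | intermediate
18 | (2R,3R)-7-(benzyloxy)-2,3-bis[(benzyloxy)methyl]-8-hydroxy-6-methoxy-3,4-dihydronaphthalen-1(2H)-one | O=C1c2c(O)c(OCc3ccccc3)c(OC)cc2C[C@@H](COCc2ccccc2)[C@@H]1COCc1ccccc1 | intermediate
19 | (2R,3R)-7-(benzyloxy)-2,3-bis[(benzyloxy)methyl]-6,8-dimethoxy-3,4-dihydronaphthalen-1(2H)-one | O=C1c2c(OC)c(OCc3ccccc3)c(OC)cc2C[C@@H](COCc2ccccc2)[C@@H]1COCc1ccccc1 | intermediate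
20 | 4-bromo-2,6-dimethoxyphenol | COc1cc(Br)cc(OC)c1O | starting material
21 | 2-(benzyloxy)-5-bromo-1,3-dimethoxybenzene | COc1cc(Br)cc(OC)c1OCc1ccccc1 | intermediate
22 | [4-(benzyloxy)-3,5-dimethoxyphenyl]lithium | [Li]c1cc(OC)c(OCc2ccccc2)c(OC)c1 | intermediate
23 | [4-(benzyloxy)-3,5-dimethoxyphenyl]cerium dichloride | Cl[Ce](Cl)c1cc(OC)c(OCc2ccccc2)c(OC)c1 | intermediate
24 | (2R,3R)-1-[4-(benzyloxy)-3,5-dimethoxyphenyl]-7-(benzyloxy)-2,3-bis[(benzyloxy)methyl]-6,8-dimethoxy-1,2,3,4-tetrahydronaphthalen-1-ol (C1 epimers) | OC1(c2cc(OC)c(OCc3ccccc3)c(OC)c2)c2c(OC)c(OCc3ccccc3)c(OC)cc2C[C@@H](COCc2ccccc2)[C@@H]1COCc1ccccc1 | intermediate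
25 | (2R,3R)-1-[4-(benzyloxy)-3,5-dimethoxyphenyl]-7-(benzyloxy)-2,3-bis[(benzyloxy)methyl]-6,8-dimethoxy-1,2,3,4-tetrahydronaphthalen-1-ylium trifluoroacetate | [C+]1(c2cc(OC)c(OCc3ccccc3)c(OC)c2)c2c(OC)c(OCc3ccccc3)c(OC)cc2C[C@@H](COCc2ccccc2)[C@@H]1COCc1ccccc1.[O-]C(=O)C(F)(F)F | intermediate
26 | (1S,2R,3R)-7-(benzyloxy)-1-[4-(benzyloxy)-3,5-dimethoxyphenyl]-2,3-bis[(benzyloxy)methyl]-6,8-dimethoxy-1,2,3,4-tetrahydronaphthalene | COc1cc([C@H]2c3c(cc(OC)c(OCc4ccccc4)c3OC)C[C@@H](COCc3ccccc3)[C@@H]2COCc2ccccc2)cc(OC)c1OCc1ccccc1 | intermediate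
27 | (1S,2R,3R)-1-(4-hydroxy-3,5-dimethoxyphenyl)-2,3-bis(hydroxymethyl)-6,8-dimethoxy-1,2,3,4-tetrahydronaphthalen-7-ol | COc1cc([C@H]2c3c(cc(OC)c(O)c3OC)C[C@@H](CO)[C@@H]2CO)cc(OC)c1O | target

## Step count and risks

Total step count: 15. Longest linear sequence: 10 steps (steps 1, 2, 3, 4, 5, 10, 11, 13, 14, 15).

Steps most likely to fail:

Step 10. The cycloaddition may be outrun by desilylation of the hindered, tetra-oxygenated diene, or adduct 16 may lose bromine reductively or rearrange in place of eliminating HBr, so that ring A does not reach the phenol level. The fallback separates bond formation from aromatisation and sets out from the non-brominated enone 5 and diene 15. A TiCl4-mediated vinylogous Mukaiyama–Michael addition (CH2Cl2, −78 °C) forms C5–C4a and gives methyl 2-(benzyloxy)-4-{3,4-trans-bis[(benzyloxy)methyl]-5-oxocyclohexyl}-3-methoxybut-2-enoate F1. Dieckmann closure with KOt-Bu in THF can only proceed through the C8a enolate onto the ester (C8–C8a) and gives the enolised bicyclic diketone (2R,3R)-7-(benzyloxy)-2,3-bis[(benzyloxy)methyl]-6-methoxy-3,4,4a,5-tetrahydronaphthalene-1,8(2H,8aH)-dione F2. Dehydrogenation with DDQ in dioxane should then give the phenol, and the fallback comes back to the route at 18.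

Step 14. Hydride may enter C1 on the face that leaves the aryl group cis to the C2 arm, and reversible loss of the C2 proton from cation 25 may erode the C2 configuration. The fallback sets out from 24 and replaces the free cation by stereospecific surface hydrogenolysis. In 24 the aryl group is expected cis to the C2 arm and the hydroxyl trans (pseudo-axial entry of the aryl-cerium reagent anti to the pseudo-axial C2–H). Hydrogenolysis of the benzylic C1–O bond over Pd(OH)2/C (H2, EtOAc/MeOH, a little AcOH) proceeds with inversion, which places H cis and aryl trans to the C2 arm, and removes the four benzyl groups in the same operation. Should the other C1 epimer of 24 predominate, W-2 Raney nickel in ethanol (retention) would cleave the C1–O bond before the Pd debenzylation. The fallback comes back to the route at 27 and makes no compound outside the list (none F0).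

Step 3. The ene reaction of SeO2 with a 1,2-disubstituted ring alkene may be slow, with incomplete conversion and over-oxidation to diol and enone mixtures. The fallback sets out from 3 and reaches the same allylic alcohol by two allylic transpositions of fixed regiochemistry. Photooxygenation (O2, tetraphenylporphyrin, hν, CH2Cl2) in the presence of Ac2O, pyridine and DMAP gives the Schenck ene product 4,5-trans-bis[(benzyloxy)methyl]cyclohex-2-en-1-yl hydroperoxide F3, which is dehydrated in the same flask to (4R,5R)-4,5-bis[(benzyloxy)methyl]cyclohex-2-en-1-one F4. Nucleophilic epoxidation (H2O2, NaOH, MeOH, 0 °C) gives 4,5-trans-bis[(benzyloxy)methyl]-2,3-epoxycyclohexan-1-one F5. Wharton transposition (N2H4·H2O, AcOH cat., MeOH) moves the oxygen next to the ring stereocentre, and the fallback comes back to the route at 4.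

## Further compounds

F1 | step 10 | methyl 2-(benzyloxy)-4-{3,4-trans-bis[(benzyloxy)methyl]-5-oxocyclohexyl}-3-methoxybut-2-enoate (mixture at the ring attachment carbon and of alkene isomers) | O=C1CC(CC(OC)=C(OCc2ccccc2)C(=O)OC)C[C@@H](COCc2ccccc2)[C@@H]1COCc1ccccc1
F2 | step 10 | (2R,3R)-7-(benzyloxy)-2,3-bis[(benzyloxy)methyl]-6-methoxy-3,4,4a,5-tetrahydronaphthalene-1,8(2H,8aH)-dione (enolised) | O=C1C2C(=O)C(OCc3ccccc3)=C(OC)CC2C[C@@H](COCc2ccccc2)[C@@H]1COCc1ccccc1
F0 | step 14 | none | none
F3 | step 3 | 4,5-trans-bis[(benzyloxy)methyl]cyclohex-2-en-1-yl hydroperoxide (C1 epimers) | C1C(OO)C=C[C@@H](COCc2ccccc2)[C@@H]1COCc1ccccc1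
F4 | step 3 | (4R,5R)-4,5-bis[(benzyloxy)methyl]cyclohex-2-en-1-one | C1C(=O)C=C[C@@H](COCc2ccccc2)[C@@H]1COCc1ccccc1
F5 | step 3 | 4,5-trans-bis[(benzyloxy)methyl]-2,3-epoxycyclohexan-1-one | C1C(=O)C2OC2[C@@H](COCc2ccccc2)[C@@H]1COCc1ccccc1
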